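The furan is disconnected to an acyclic 2-alkynyl oxirane. Ring atoms O1, C5 and C4 are the oxirane, with C4 its quaternary carbon carrying the (R)-carbinol side chain, and C3 and C2 are the two carbons of the aryl alkyne. One silver-catalysed cycloisomerisation forms the O1–C2 bond, cleaves the C4–O bond and aromatises, which fixes the 2-aryl-4-alkyl pattern in a single operation. The precursor is assembled from methyl (R)-glycidate (source of the stereocentre), an isobutenyl Grignard reagent, a bis-silylated 2,5-dihydroxyphenyl acetylide and a sulfur ylide. All three oxygens are carried as tert-butyldimethylsilyl (TBS) ethers.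

Key step: step 8

Remark: the carbinol oxygen is carried as a TBS ether because a triethylsilyl ether would be expected to fall off under catalytic TsOH in methanol, and a free hydroxyl next to the oxirane could itself add to the activated alkyne; compounds 1 and 2 are taken as commercially available.

Step 1
Reactants: 1 methyl (R)-glycidate [methyl (2R)-oxirane-2-carboxylate]; 2 2-methyl-1-propenylmagnesium bromide
Product: 3 methyl (2R)-2-hydroxy-5-methylhex-4-enoate
Conditions: 2 (1.3 equiv), CuI (10 mol %), THF, −78 → −40 °C
Reagents that add atoms: none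
Why: Copper-catalysed Grignard (organocuprate) opening of the epoxide should occur at the unhindered CH2 terminus faster than addition to the ester at low temperature, and since C2 makes and breaks no bond the (R) configuration of 1 is carried over.

Step 2
Reactants: 3 methyl (2R)-2-hydroxy-5-methylhex-4-enoate
Product: 4 methyl (2R)-2-[(tert-butyldimethylsilyl)oxy]-5-methylhex-4-enoate
Conditions: TBSCl, imidazole, DMF, rt
Reagents that add atoms: tert-butyldimethylsilyl chloride, CC(C)(C)[Si](C)(C)Cl
Why: Imidazole-promoted O-silylation of a secondary alcohol is routine and touches no bond at the stereocentre.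

Step 3
Reactants: 4 methyl (2R)-2-[(tert-butyldimethylsilyl)oxy]-5-methylhex-4-enoate
Product: 5 (2R)-2-[(tert-butyldimethylsilyl)oxy]-N-methoxy-N,5-dimethylhex-4-enamide (Weinreb amide)
Conditions: MeNH(OMe)·HCl, iPrMgCl, THF, −20 → 0 °C
Reagents that add atoms: N,O-dimethylhydroxylamine hydrochloride, CNOC.Cl
Why: Weinreb amide formation by aminolysis of the ester with the chloromagnesium amide is standard for α-silyloxy esters, and the weakly basic amide nucleophile should leave the hindered α-hydrogen, and so the configuration, alone.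

Step 4
Reactants: 6 2,5-dihydroxybenzaldehyde
Product: 7 2,5-bis[(tert-butyldimethylsilyl)oxy]benzaldehyde
Conditions: TBSCl (2.4 equiv), imidazole, DMF, rt
Reagents that add atoms: tert-butyldimethylsilyl chloride, CC(C)(C)[Si](C)(C)Cl
Why: Imidazole-promoted silylation should cap both phenols, giving base-stable, bulky and poorly nucleophilic aryl ethers that can be removed with fluoride at the end.

Step 5
Reactants: 7 2,5-bis[(tert-butyldimethylsilyl)oxy]benzaldehyde
Product: 8 1,4-bis[(tert-butyldimethylsilyl)oxy]-2-(2,2-dibromoethenyl)benzene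
Conditions: CBr4, PPh3, Et3N, CH2Cl2, 0 °C
Reagents that add atoms: carbon tetrabromide, BrC(Br)(Br)Br
Why: Ramirez dibromo-olefination (first half of the Corey–Fuchs sequence) is reliable for aryl aldehydes, and the amine buffer protects the aryl silyl ethers from adventitious acid.

Step 6
Reactants: 8 1,4-bis[(tert-butyldimethylsilyl)oxy]-2-(2,2-dibromoethenyl)benzene; 5 (2R)-2-[(tert-butyldimethylsilyl)oxy]-N-methoxy-N,5-dimethylhex-4-enamide
Product: 10 (4R)-1-{2,5-bis[(tert-butyldimethylsilyl)oxy]phenyl}-4-[(tert-butyldimethylsilyl)oxy]-7-methyloct-6-en-1-yn-3-one, via lithium arylacetylide 9 (not isolated)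
Conditions: 8 (1.3 equiv), n-BuLi (2.5 equiv), THF, −78 °C; then 5, −78 → −20 °C; cold 1 M aq. HCl
Reagents that add atoms: none
Why: Bromine–lithium exchange and Fritsch–Buttenberg–Wiechell rearrangement (second half of the Corey–Fuchs sequence) give the lithium acetylide, whose acylation by the Weinreb amide stops at the chelated tetrahedral adduct and so gives the ynone without over-addition, while the cold acidic quench protonates the released hydroxylamine before it can add to the ynone.

Step 7
Reactants: 10 (4R)-1-{2,5-bis[(tert-butyldimethylsilyl)oxy]phenyl}-4-[(tert-butyldimethylsilyl)oxy]-7-methyloct-6-en-1-yn-3-one; 11 trimethylsulfonium iodide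
Product: 12 2-({2,5-bis[(tert-butyldimethylsilyl)oxy]phenyl}ethynyl)-2-[(1R)-1-[(tert-butyldimethylsilyl)oxy]-4-methylpent-3-en-1-yl]oxirane, both epimers at the oxirane quaternary carbon
Conditions: 11, n-BuLi, THF, −10 °C; then 10, −78 → 0 °C
Reagents that add atoms: none
Why: In this Corey–Chaykovsky epoxidation the unstabilised dimethylsulfonium methylide should add 1,2 to the ynone carbonyl under kinetic control and the betaine should close to the oxirane; the new quaternary centre forms unselectively, which is harmless because it becomes sp2 in step 8, and the cold, fast addition is meant to outrun enolisation at the neighbouring stereocentre.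

Step 8
Reactants: 12 2-({2,5-bis[(tert-butyldimethylsilyl)oxy]phenyl}ethynyl)-2-[(1R)-1-[(tert-butyldimethylsilyl)oxy]-4-methylpent-3-en-1-yl]oxirane
Product: 13 2-{2,5-bis[(tert-butyldimethylsilyl)oxy]phenyl}-4-[(1R)-1-[(tert-butyldimethylsilyl)oxy]-4-methylpent-3-en-1-yl]furan
Conditions: AgOTf (10 mol %), TsOH·H2O (5 mol %), CH2Cl2/MeOH (9:1), rt, dark, short reaction time
Reagents that add atoms: none
Why: With the acid co-catalyst, methanol opens the oxirane at the propargylic quaternary carbon C4 (or the oxirane oxygen attacks directly), monovalent silver π-activates the alkyne, and the oxygen left on the CH2 group (future O1 and C5) adds anti to the aryl-bearing alkyne carbon to form O1–C2; protodeargentation at C3 and loss of methanol across C4–C5 then aromatise. The closest known reaction type is the silver- or gold-catalysed cycloisomerisation of 2-alkynyl oxiranes to furans, with the cyclodehydration of 3-alkyne-1,2-diols as its stepwise relative. The single ring formed, the furan, closes in a 5-endo-dig mode. No stereocentre is created: the oxirane quaternary carbon becomes sp2, so both epimers of 12 converge, and the (R)-carbinol carbon, although adjacent to the reacting C4, makes and breaks no bond and should be retained. The step needs attack by the oxirane-derived oxygen to win over 1,6-enyne cyclisation with the prenyl alkene, over benzofuran formation through the ortho aryl oxygen, over attack by the carbinol oxygen and over a 1,2-hydride shift to a cationic C4; the weakly carbophilic silver catalyst, the favourable 5-endo geometry of the CH2–O nucleophile, the bulky and poorly nucleophilic silyl ethers on the other three oxygens and the trapping of C4 by methanol should secure this. The electron-rich aryl group polarises the alkyne so that C2 is the electrophilic carbon.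

Step 9
Reactants: 13 2-{2,5-bis[(tert-butyldimethylsilyl)oxy]phenyl}-4-[(1R)-1-[(tert-butyldimethylsilyl)oxy]-4-methylpent-3-en-1-yl]furan
Product: 15 2-{4-[(1R)-4-methyl-1-[(3-methylbutanoyl)oxy]pent-3-en-1-yl]furan-2-yl}-1,4-phenylene bis(3-methylbutanoate), via triol 14 (not isolated)
Conditions: TBAF (4 equiv), THF, 0 °C → rt, Ar; then (iPrCH2CO)2O, Et3N, DMAP (cat.), 0 °C → rt
Reagents that add atoms: 3-methylbutanoic anhydride, CC(C)CC(=O)OC(=O)CC(C)C
Why: Fluoride desilylation followed in the same flask by DMAP-catalysed acylation should esterify all three oxygens without isolating the air-sensitive hydroquinone, under non-acidic conditions that cannot ionise the furylic C–O bond.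

Step 10
Reactants: 15 2-{4-[(1R)-4-methyl-1-[(3-methylbutanoyl)oxy]pent-3-en-1-yl]furan-2-yl}-1,4-phenylene bis(3-methylbutanoate)
Product: 16 (1R)-1-[5-(2,5-dihydroxyphenyl)furan-3-yl]-4-methylpent-3-en-1-yl 3-methylbutanoate (target)
Conditions: pyrrolidine (excess), degassed THF, 0 °C → rt, Ar
Reagents that add atoms: none
Why: Chemoselective aminolysis of aryl esters relies on phenoxide being a far better leaving group than a secondary alkoxide, so the two aryl esters should be cleaved while the furylic ester and the stereocentre stay untouched.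

Compound list
1 | methyl (2R)-oxirane-2-carboxylate (methyl (R)-glycidate) | COC(=O)[C@H]1CO1 | starting material
2 | 2-methyl-1-propenylmagnesium bromide | CC(C)=C[Mg]Br | starting material
3 | methyl (2R)-2-hydroxy-5-methylhex-4-enoate | CC(C)=CC[C@@H](O)C(=O)OC | intermediate
4 | methyl (2R)-2-[(tert-butyldimethylsilyl)oxy]-5-methylhex-4-enoate | CC(C)=CC[C@@H](O[Si](C)(C)C(C)(C)C)C(=O)OC | intermediate
5 | (2R)-2-[(tert-butyldimethylsilyl)oxy]-N-methoxy-N,5-dimethylhex-4-enamide | CC(C)=CC[C@@H](O[Si](C)(C)C(C)(C)C)C(=O)N(C)OC | intermediate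
6 | 2,5-dihydroxybenzaldehyde | O=Cc1cc(O)ccc1O | starting material
7 | 2,5-bis[(tert-butyldimethylsilyl)oxy]benzaldehyde | O=Cc1cc(O[Si](C)(C)C(C)(C)C)ccc1O[Si](C)(C)C(C)(C)C | intermediate
8 | 1,4-bis[(tert-butyldimethylsilyl)oxy]-2-(2,2-dibromoethenyl)benzene | BrC(Br)=Cc1cc(O[Si](C)(C)C(C)(C)C)ccc1O[Si](C)(C)C(C)(C)C | intermediate
9 | lithium {2,5-bis[(tert-butyldimethylsilyl)oxy]phenyl}acetylide | [Li]C#Cc1cc(O[Si](C)(C)C(C)(C)C)ccc1O[Si](C)(C)C(C)(C)C | intermediate (not isolated)
10 | (4R)-1-{2,5-bis[(tert-butyldimethylsilyl)oxy]phenyl}-4-[(tert-butyldimethylsilyl)oxy]-7-methyloct-6-en-1-yn-3-one | CC(C)=CC[C@@H](O[Si](C)(C)C(C)(C)C)C(=O)C#Cc1cc(O[Si](C)(C)C(C)(C)C)ccc1O[Si](C)(C)C(C)(C)C | intermediate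
11 | trimethylsulfonium iodide | C[S+](C)C.[I-] | starting material
12 | 2-({2,5-bis[(tert-butyldimethylsilyl)oxy]phenyl}ethynyl)-2-[(1R)-1-[(tert-butyldimethylsilyl)oxy]-4-methylpent-3-en-1-yl]oxirane, both oxirane epimers | CC(C)=CC[C@@H](O[Si](C)(C)C(C)(C)C)C1(CO1)C#Cc1cc(O[Si](C)(C)C(C)(C)C)ccc1O[Si](C)(C)C(C)(C)C | intermediate
13 | 2-{2,5-bis[(tert-butyldimethylsilyl)oxy]phenyl}-4-[(1R)-1-[(tert-butyldimethylsilyl)oxy]-4-methylpent-3-en-1-yl]furan | CC(C)=CC[C@@H](O[Si](C)(C)C(C)(C)C)c1coc(-c2cc(O[Si](C)(C)C(C)(C)C)ccc2O[Si](C)(C)C(C)(C)C)c1 | intermediate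
14 | 2-{4-[(1R)-1-hydroxy-4-methylpent-3-en-1-yl]furan-2-yl}benzene-1,4-diol | CC(C)=CC[C@@H](O)c1coc(-c2cc(O)ccc2O)c1 | intermediate (not isolated)
15 | 2-{4-[(1R)-4-methyl-1-[(3-methylbutanoyl)oxy]pent-3-en-1-yl]furan-2-yl}-1,4-phenylene bis(3-methylbutanoate) | CC(C)=CC[C@@H](OC(=O)CC(C)C)c1coc(-c2cc(OC(=O)CC(C)C)ccc2OC(=O)CC(C)C)c1 | intermediate
16 | (1R)-1-[5-(2,5-dihydroxyphenyl)furan-3-yl]-4-methylpent-3-en-1-yl 3-methylbutanoate | CC(C)=CC[C@@H](OC(=O)CC(C)C)c1coc(-c2cc(O)ccc2O)c1 | target

Total step count: 10
Longest linear sequence: 8 steps (steps 1, 2, 3, 6, 7, 8, 9, 10)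

Steps most likely to fail

Step 8. The cyclisation may be diverted in several ways. Methanol may open the oxirane at the CH2 terminus instead of C4, which gives an adduct that cannot close. The activated alkyne may be intercepted by the prenyl alkene. A silyl group may be lost in the acidic methanol, which frees an oxygen that then cyclises in the wrong sense. Fallback, from 12 back to 13: the oxirane of 12 is hydrolysed with water (catalytic HClO4, THF/H2O, 0 °C) to (3R)-2-({2,5-bis[(tert-butyldimethylsilyl)oxy]phenyl}ethynyl)-3-[(tert-butyldimethylsilyl)oxy]-6-methylhept-5-ene-1,2-diol F1. Either regiochemistry of water attack leads to this same diol. The isolated diol is then cyclodehydrated with AgNO3 on silica gel in CH2Cl2 at rt, the established 5-endo-dig furan synthesis from 3-alkyne-1,2-diols, which delivers 13 without methanol or sulfonic acid.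

Step 7. The ylide may add in a conjugate sense to the ynone, or may act as a base and enolise the ketone, which would erode the configuration at the adjacent carbinol carbon. Fallback, from 5 (with 8) back to 12: the order of bond formation is reversed. Weinreb amide 5 is treated with chloromethyllithium (ICH2Cl, MeLi·LiBr, THF, −78 °C) to give (3R)-3-[(tert-butyldimethylsilyl)oxy]-1-chloro-6-methylhept-5-en-2-one F2. The weakly basic lithium acetylide 9, generated from 8 as in step 6, is added at −78 °C to give the chlorohydrin (3R)-2-({2,5-bis[(tert-butyldimethylsilyl)oxy]phenyl}ethynyl)-3-[(tert-butyldimethylsilyl)oxy]-1-chloro-6-methylhept-5-en-2-ol F3 as its lithium alkoxide. This closes to oxirane 12 on warming to rt, and no ynone and no ylide are involved.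

Step 10. Discrimination between the aryl esters and the furylic ester may be incomplete, and the liberated hydroquinone may oxidise in the basic amine medium. Fallback, from 14 back to 16: the esters are no longer differentiated; the oxygens are differentiated by protecting groups instead. Triol 14 is isolated after the fluoride treatment of 13 and its two phenols are silylated selectively (TBSCl 2.1 equiv, Et3N, CH2Cl2, 0 °C) to give (1R)-1-(5-{2,5-bis[(tert-butyldimethylsilyl)oxy]phenyl}furan-3-yl)-4-methylpent-3-en-1-ol F4. The free secondary alcohol is acylated (3-methylbutanoyl chloride, pyridine, DMAP, CH2Cl2, 0 °C) to give (1R)-1-(5-{2,5-bis[(tert-butyldimethylsilyl)oxy]phenyl}furan-3-yl)-4-methylpent-3-en-1-yl 3-methylbutanoate F5. Buffered fluoride (TBAF/AcOH, THF, 0 °C) then removes the aryl silyl ethers under near-neutral conditions to give 16.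

Further compounds
F1 | step 8 | (3R)-2-({2,5-bis[(tert-butyldimethylsilyl)oxy]phenyl}ethynyl)-3-[(tert-butyldimethylsilyl)oxy]-6-methylhept-5-ene-1,2-diol, both C2 epimers | CC(C)=CC[C@@H](O[Si](C)(C)C(C)(C)C)C(O)(CO)C#Cc1cc(O[Si](C)(C)C(C)(C)C)ccc1O[Si](C)(C)C(C)(C)C
F2 | step 7 | (3R)-3-[(tert-butyldimethylsilyl)oxy]-1-chloro-6-methylhept-5-en-2-one | CC(C)=CC[C@@H](O[Si](C)(C)C(C)(C)C)C(=O)CCl
F3 | step 7 | (3R)-2-({2,5-bis[(tert-butyldimethylsilyl)oxy]phenyl}ethynyl)-3-[(tert-butyldimethylsilyl)oxy]-1-chloro-6-methylhept-5-en-2-ol, both C2 epimers | CC(C)=CC[C@@H](O[Si](C)(C)C(C)(C)C)C(O)(CCl)C#Cc1cc(O[Si](C)(C)C(C)(C)C)ccc1O[Si](C)(C)C(C)(C)C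
F4 | step 10 | (1R)-1-(5-{2,5-bis[(tert-butyldimethylsilyl)oxy]phenyl}furan-3-yl)-4-methylpent-3-en-1-ol | CC(C)=CC[C@@H](O)c1coc(-c2cc(O[Si](C)(C)C(C)(C)C)ccc2O[Si](C)(C)C(C)(C)C)c1
F5 | step 10 | (1R)-1-(5-{2,5-bis[(tert-butyldimethylsilyl)oxy]phenyl}furan-3-yl)-4-methylpent-3-en-1-yl 3-methylbutanoate | CC(C)=CC[C@@H](OC(=O)CC(C)C)c1coc(-c2cc(O[Si](C)(C)C(C)(C)C)ccc2O[Si](C)(C)C(C)(C)C)c1
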